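The readings are simulated on assumed constants; scatter was added.

A closed, stirred vessel holds a racemate of the two substrates under a held gas supply, with single-handed free catalyst, racemization catalyst and impurity. The new flask is the last recipe below.

in all of them: left-handed substrate 41 mM; right-handed substrate 41 mM; gas 9.7 mM (held); free catalyst 0.20 mM

| flask | racemization catalyst | impurity | remark | time |
|---|---|---|---|---|
| south-west | 57 µM | 13 µM | run made earlier |  |
| north-east | 90 µM | 13 µM | run made earlier |  |
| south-east | 41 µM | 6.5 µM | run made earlier |  |
| flask | 41 µM | 13 µM |  | 30 min |

| run | time / min | left-handed product / % | right-handed product / % | left-handed substrate / % |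
|---|---|---|---|---|
| south-west | 3.00 | 3.6 | 0 | 47.3 |
| south-west | 6.00 | 5.0 | 0 | 45.6 |
| south-west | 10.0 | 9.5 | 1.4 | 44.9 |
| south-west | 12.0 | 12.4 | 0.3 | 45.1 |
| south-west | 15.0 | 15.1 | 3.4 | 42.3 |
| south-west | 20.0 | 19.1 | 1.1 | 37.8 |
| north-east | 1.33 | 1.2 | 0 | 50.3 |
| north-east | 4.00 | 4.9 | 1.3 | 48.0 |
| north-east | 6.00 | 5.3 | 0 | 47.4 |
| north-east | 10.0 | 11.2 | 0.8 | 42.8 |
| north-east | 15.0 | 14.9 | 0.6 | 42.7 |
| north-east | 20.0 | 20.6 | 3.0 | 39.4 |
| south-east | 4.00 | 3.6 | 0 | 46.7 |
| south-east | 8.00 | 8.5 | 1.7 | 45.4 |
| south-east | 10.0 | 11.6 | 0.1 | 45.2 |
| south-east | 15.0 | 14.8 | 2.1 | 42.0 |
| south-east | 20.0 | 19.6 | 1.7 | 37.8 |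

(each reading ± 1 percentage point)

- free catalyst is single-handed; left-handed substrate and right-handed substrate are mirror images of each other, charged as a racemate, each of them at the stated concentration
- at the start none of the gas is in solution
- an excess is the difference of the two amounts in percent of their sum
- an excess is below zero if the other one leads

* left-handed product and right-handed product together, in percent of the left-handed substrate and right-handed substrate charged together, at 30 min
* excess of left-handed product over right-handed product in the product at 30 min
* whether the exchange between left-handed substrate and right-handed substrate keeps pace with the reaction: how far the product's excess at 30 min gets from its value without exchange to its value with instant exchange (above 80% keeps pace, below 20% hardly takes part, else lags behind)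

The racemate is my zero. With no exchange, left-handed substrate stands at half the charge minus left-handed product. With instant exchange the two substrates stay equal, so it stands higher by half the difference of the products. In the south-east run at 20.0 min the reading covers 0.827 of that gap. This is the refill share, the part of the gap that the left-handed substrate has regained, zero for no exchange and one for instant exchange. The south-west run gives 0.767 and the north-east run 1.14, and one reading's scatter moves a share by about 0.112.

So exchange looks close to instant in these runs, but the share alone doesn't reach the new flask, whose charge differs. If impurity removes racemization catalyst one-for-one, the flask keeps 28.0 µM against 34.5 µM in the south-east run. If the shortfall from one grows inversely with that amount, I expect a share of 0.787, and I take it to hold at 30 min too. That share belongs to the substrate and the line of 80% to the product's excess, so I use it as a rough guide: it stands closer to that line than the scatter of a share.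

The forecast is firmer: 31% product, an excess of 82%, and an exchange that keeps pace, on the ground that “racemization is much faster than reaction”.

The flask gives 33.1% product and an excess of 83.9%, and its exchange keeps pace, at 91% of the way.

    racemization catalyst + impurity → spent catalyst B (k = 1.71 × 10⁵ M⁻¹ min⁻¹)
    reagent + free catalyst + left-handed substrate → free catalyst + left-handed product (k = 1.63 × 10⁵ M⁻² min⁻¹)
    reagent + free catalyst + right-handed substrate → free catalyst + right-handed product (k = 13700 M⁻² min⁻¹)
    left-handed substrate + racemization catalyst ⇌ right-handed substrate + racemization catalyst, rate k4*[racemization catalyst]*[left-handed substrate] forward; the back reaction follows from the equilibrium constant (k = 30100 M⁻¹ min⁻¹)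
    gas ⇌ reagent, rate k5*(csat - [reagent]) (kL = 0.105 min⁻¹)
    2 racemization catalyst → spent catalyst A (k = 2140 M⁻¹ min⁻¹)

The flask's refill share at 30.0 min is 0.915, above my 0.787. At that time racemization catalyst stands at 14.8% of its charge, yet the forward exchange takes left-handed substrate at 0.183 min⁻¹ while reaction takes it at 0.0313 min⁻¹, a faster exchange. In the neighbour flask, charged with 0.010 mM of racemization catalyst, less than the impurity, racemization catalyst stands at 0% at 30.0 min and the refill share is 0.0158.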